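Ring B of the target (C1 1,1-dimethylallyl, C2 H, C3 enone carbon, C4 OMe, C5 OH, C6 OH) has its quaternary benzylic carbon on C1 and a hydroxyl on the adjacent C6. These two ortho bonds are disconnected together to a C1–C6 aryne: prenylmagnesium chloride adds through its γ-carbon at C1, and the arylmagnesium left at C6 is oxidised in the same flask, so the C1–C and C6–O bonds form in one operation. The aryne comes from MOM-protected 5-bromoguaiacol, deprotonated between OMOM and bromine. The C3 aldehyde is then introduced by methoxy-directed lithiation, and Claisen–Schmidt condensation followed by acetal cleavage gives the chalcone.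

Key step: step 3

Remark: the target has no stereocentre, so the E enone (set in step 7) is its only stereochemical element; bromine in 1 and 2 is para to the methoxy group, which is the C1/C4 relationship of ring B, so the aryne spans C1–C6 as required.

Step 1
Reactants: 1 5-bromo-2-methoxyphenol
Product: 2 4-bromo-1-methoxy-2-(methoxymethoxy)benzene
Conditions: NaH, MOMCl, THF, 0 → 25 °C
Reagents that add atoms: chloromethyl methyl ether (MOMCl), COCCl
Why: Williamson-type O-alkylation of the sodium phenoxide by the reactive α-chloro ether; the acetal installed here later acidifies the neighbouring ring proton and chelates magnesium.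

Step 2
Reactants: 3 prenyl chloride (1-chloro-3-methylbut-2-ene)
Product: 4 prenylmagnesium chloride
Conditions: Mg turnings (3 equiv), THF, 0 °C, slow addition; solution titrated and used directly
Reagents that add atoms: magnesium, [Mg]
Why: Grignard reagent formation by insertion of magnesium metal into the allylic C–Cl bond, with slow addition of dilute chloride to excess magnesium at 0 °C to keep Wurtz coupling low.

Step 3
Reactants: 2 4-bromo-1-methoxy-2-(methoxymethoxy)benzene; 4 prenylmagnesium chloride
Product: 9 3-methoxy-2-(methoxymethoxy)-6-(2-methylbut-3-en-2-yl)phenol, via aryllithium 5 (not isolated), via aryne 6 (not isolated), via arylmagnesium chloride 7 (not isolated), via arylboronate 8 (not isolated)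
Conditions: lithium 2,2,6,6-tetramethylpiperidide (LiTMP, 1.2 equiv), THF, −78 °C; 4 (3 equiv), −78 → 25 °C; B(OMe)3, 0 → 25 °C; 30% aq H2O2, 2 M NaOH, 0 → 25 °C
Reagents that add atoms: hydrogen peroxide, OO
Why: LiTMP removes the ring proton flanked by OMOM and bromine (the most acidic site, with two ortho activators), and on warming aryllithium 5 expels LiBr to give aryne 6; the allylic Grignard 4 then adds across the strained triple bond through a six-membered, magnesium-ene type transition state in which its tertiary γ-carbon bonds to the aryne carbon remote from OMOM and magnesium is delivered to the carbon beside it, giving 7. Borylation of 7 with B(OMe)3 and alkaline peroxide oxidation of boronate 8 (aryl 1,2-shift from boron to oxygen) then install the hydroxyl, so one flask forms both the aryl–C(quaternary) and the aryl–O bond. The closest known reaction type is the carbomagnesiation of base-generated arynes by aryl and allylic Grignard reagents with electrophilic capture of the resulting ortho-substituted arylmagnesium, joined here to the routine borylation–oxidation of aryl Grignards. No ring is closed and no stereocentre is created. Two selectivities are required: the site of attack on the aryne, which the inductively withdrawing OMOM group fixes by making the distal carbon the electrophilic one and by chelating magnesium at the proximal carbon, and allylic transposition of the prenyl unit, which the cyclic SE2' delivery characteristic of prenylmagnesium reagents and the unhindered in-plane approach to an aryne carbon should secure.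

Step 4
Reactants: 9 3-methoxy-2-(methoxymethoxy)-6-(2-methylbut-3-en-2-yl)phenol
Product: 10 1-methoxy-2,3-bis(methoxymethoxy)-4-(2-methylbut-3-en-2-yl)benzene
Conditions: NaH, MOMCl, DMF, 0 → 25 °C
Reagents that add atoms: chloromethyl methyl ether (MOMCl), COCCl
Why: Williamson-type O-alkylation; the small electrophile and the unencumbered sodium phenoxide in DMF should overcome the flanking acetal and quaternary carbon.

Step 5
Reactants: 10 1-methoxy-2,3-bis(methoxymethoxy)-4-(2-methylbut-3-en-2-yl)benzene
Product: 12 2-methoxy-3,4-bis(methoxymethoxy)-5-(2-methylbut-3-en-2-yl)benzaldehyde, via aryllithium 11 (not isolated)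
Conditions: n-BuLi, TMEDA, Et2O, 0 → 25 °C; DMF, −78 → 0 °C; H2O
Reagents that add atoms: N,N-dimethylformamide (DMF), CN(C)C=O
Why: Directed ortho-metalation followed by DMF formylation: the only ring hydrogen next to an oxygen substituent is the one ortho to the methoxy group (the other lies beside the quaternary carbon), so lithiation can occur only at the future C3, as in the lithiation of 1,2,3-trialkoxybenzenes.

Step 6
Reactants: 13 4'-hydroxyacetophenone
Product: 14 4'-(methoxymethoxy)acetophenone
Conditions: NaH (1.05 equiv), MOMCl, THF, 0 → 25 °C
Reagents that add atoms: chloromethyl methyl ether (MOMCl), COCCl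
Why: Williamson-type O-alkylation of the phenoxide, which forms far more readily than the ketone enolate with one equivalent of base.

Step 7
Reactants: 12 2-methoxy-3,4-bis(methoxymethoxy)-5-(2-methylbut-3-en-2-yl)benzaldehyde; 14 4'-(methoxymethoxy)acetophenone
Product: 16 (E)-3-[2-methoxy-3,4-bis(methoxymethoxy)-5-(2-methylbut-3-en-2-yl)phenyl]-1-[4-(methoxymethoxy)phenyl]prop-2-en-1-one, via aldol adduct 15 (not isolated)
Conditions: KOH, EtOH/H2O, 25 °C
Reagents that add atoms: none
Why: Claisen–Schmidt condensation: the non-enolisable aldehyde accepts the potassium enolate of 14, and E1cB loss of hydroxide from the aldol gives the conjugated enone as the thermodynamically preferred E isomer with aryl and aroyl groups trans.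

Step 8
Reactants: 16 (E)-3-[2-methoxy-3,4-bis(methoxymethoxy)-5-(2-methylbut-3-en-2-yl)phenyl]-1-[4-(methoxymethoxy)phenyl]prop-2-en-1-one
Product: 17 (E)-3-[3,4-dihydroxy-2-methoxy-5-(2-methylbut-3-en-2-yl)phenyl]-1-(4-hydroxyphenyl)prop-2-en-1-one (target)
Conditions: 3 M aq HCl, MeOH, 40 °C, under argon
Reagents that add atoms: none
Why: Acid-catalysed methanolysis (transacetalisation) of the three aryl MOM ethers should release the phenols under conditions mild enough for the enone and the terminal alkene, and the E alkene is retained.

Compound list
1 | 5-bromo-2-methoxyphenol | COc1ccc(Br)cc1O | starting material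
2 | 4-bromo-1-methoxy-2-(methoxymethoxy)benzene | COCOc1cc(Br)ccc1OC | intermediate
3 | prenyl chloride (1-chloro-3-methylbut-2-ene) | CC(C)=CCCl | starting material
4 | prenylmagnesium chloride [(3-methylbut-2-en-1-yl)magnesium chloride] | CC(C)=CC[Mg]Cl | intermediate
5 | [6-bromo-3-methoxy-2-(methoxymethoxy)phenyl]lithium (aryllithium, not isolated) | [Li]c1c(Br)ccc(OC)c1OCOC | intermediate
6 | 1,2-didehydro-4-methoxy-3-(methoxymethoxy)benzene (aryne, not isolated) | COCOC1=C(OC)C=CC#C1 | intermediate
7 | [3-methoxy-2-(methoxymethoxy)-6-(2-methylbut-3-en-2-yl)phenyl]magnesium chloride (not isolated) | C=CC(C)(C)c1ccc(OC)c(OCOC)c1[Mg]Cl | intermediate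
8 | dimethyl [3-methoxy-2-(methoxymethoxy)-6-(2-methylbut-3-en-2-yl)phenyl]boronate (not isolated) | C=CC(C)(C)c1ccc(OC)c(OCOC)c1B(OC)OC | intermediate
9 | 3-methoxy-2-(methoxymethoxy)-6-(2-methylbut-3-en-2-yl)phenol | C=CC(C)(C)c1ccc(OC)c(OCOC)c1O | intermediate
10 | 1-methoxy-2,3-bis(methoxymethoxy)-4-(2-methylbut-3-en-2-yl)benzene | C=CC(C)(C)c1ccc(OC)c(OCOC)c1OCOC | intermediate
11 | [2-methoxy-3,4-bis(methoxymethoxy)-5-(2-methylbut-3-en-2-yl)phenyl]lithium (not isolated) | C=CC(C)(C)c1cc([Li])c(OC)c(OCOC)c1OCOC | intermediate
12 | 2-methoxy-3,4-bis(methoxymethoxy)-5-(2-methylbut-3-en-2-yl)benzaldehyde | C=CC(C)(C)c1cc(C=O)c(OC)c(OCOC)c1OCOC | intermediate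
13 | 4'-hydroxyacetophenone | CC(=O)c1ccc(O)cc1 | starting material
14 | 4'-(methoxymethoxy)acetophenone | CC(=O)c1ccc(OCOC)cc1 | intermediate
15 | 3-hydroxy-3-[2-methoxy-3,4-bis(methoxymethoxy)-5-(2-methylbut-3-en-2-yl)phenyl]-1-[4-(methoxymethoxy)phenyl]propan-1-one (racemic aldol adduct, not isolated) | C=CC(C)(C)c1cc(C(O)CC(=O)c2ccc(OCOC)cc2)c(OC)c(OCOC)c1OCOC | intermediate
16 | (E)-3-[2-methoxy-3,4-bis(methoxymethoxy)-5-(2-methylbut-3-en-2-yl)phenyl]-1-[4-(methoxymethoxy)phenyl]prop-2-en-1-one | C=CC(C)(C)c1cc(/C=C/C(=O)c2ccc(OCOC)cc2)c(OC)c(OCOC)c1OCOC | intermediate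
17 | (E)-3-[3,4-dihydroxy-2-methoxy-5-(2-methylbut-3-en-2-yl)phenyl]-1-(4-hydroxyphenyl)prop-2-en-1-one | C=CC(C)(C)c1cc(/C=C/C(=O)c2ccc(O)cc2)c(OC)c(O)c1O | target

Total step count: 8. Longest linear sequence: 6 steps (steps 1, 3, 4, 5, 7, 8).

Steps most likely to fail

(1) Step 3. Several processes could divert the reaction:
- The ortho-bromo aryllithium may transmetalate to magnesium before it loses LiBr, which would slow aryne formation.
- The prenyl unit may be delivered through its primary carbon, or to the wrong aryne carbon.
- The aryne may be captured by aryllithium 5 instead of the Grignard reagent.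
- The hindered arylmagnesium may be protonated by the liberated amine, or borylate incompletely, before oxidation.

The fallback avoids the aryne and makes the two bonds separately. It sets out from 2, which is treated with LiTMP at −78 °C in the presence of B(Oi-Pr)3, so that aryllithium 5 is borylated before LiBr can be lost. This should give diisopropyl [6-bromo-3-methoxy-2-(methoxymethoxy)phenyl]boronate F1, which alkaline H2O2 should convert into 6-bromo-3-methoxy-2-(methoxymethoxy)phenol F2. NaH/MOMCl should then give 1-bromo-4-methoxy-2,3-bis(methoxymethoxy)benzene F3. The quaternary carbon is attached to the bromine-bearing carbon by a γ-selective Suzuki–Miyaura coupling with prenylboronic acid pinacol ester (Pd(OAc)2, a bulky dialkylbiarylphosphine ligand chosen for the branched isomer, aq K3PO4, THF, 40 °C). Allyl-transposing transmetalation and fast reductive elimination should place the tertiary carbon on the ring. The fallback comes back to the route at 10.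

(2) Step 5. Deprotonation next to the weakly directing methoxy group may be slow or incomplete, and n-BuLi may be consumed by attack elsewhere, leaving unreacted 10. The fallback replaces directed deprotonation by electrophilic bromination and halogen–lithium exchange. It sets out from 9: NBS in MeCN at 0 °C should brominate the only position para to the free hydroxyl (also ortho to the methoxy group), giving 4-bromo-3-methoxy-2-(methoxymethoxy)-6-(2-methylbut-3-en-2-yl)phenol F4. NaH/MOMCl should give 1-bromo-2-methoxy-3,4-bis(methoxymethoxy)-5-(2-methylbut-3-en-2-yl)benzene F5. n-BuLi in THF at −78 °C should exchange bromine for lithium to give aryllithium 11, and DMF then gives the aldehyde. The fallback comes back to the route at 12.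

(3) Step 8. The enone is exposed to acid and methanol for as long as the slowest of three acetals needs. Conjugate addition of methanol, partial cleavage to mixtures, acid-promoted closure of the C6 hydroxyl onto the vinyl group and air oxidation of the liberated catechol may all erode the product. The fallback moves the acid treatment to the aldehyde stage and forms the enone last under neutral conditions. It sets out from 12: the same HCl/MeOH treatment, now with only two acetals and no enone, should give 3,4-dihydroxy-2-methoxy-5-(2-methylbut-3-en-2-yl)benzaldehyde F6, which can be purified. Separately, commercial 2-bromo-1-(4-hydroxyphenyl)ethanone and PPh3 should give [2-(4-hydroxyphenyl)-2-oxoethyl]triphenylphosphonium bromide F7. Aqueous Na2CO3 should convert this salt into the stabilised ylide 1-(4-hydroxyphenyl)-2-(triphenyl-λ5-phosphanylidene)ethan-1-one F8. Wittig olefination of F6 with F8 in THF at reflux should give the E enone directly, since stabilised ylides are E-selective and tolerate free phenols. The fallback comes back to the route at 17.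

Further compounds
F1 | step 3 | diisopropyl [6-bromo-3-methoxy-2-(methoxymethoxy)phenyl]boronate | COCOc1c(B(OC(C)C)OC(C)C)c(Br)ccc1OC
F2 | step 3 | 6-bromo-3-methoxy-2-(methoxymethoxy)phenol | COCOc1c(O)c(Br)ccc1OC
F3 | step 3 | 1-bromo-4-methoxy-2,3-bis(methoxymethoxy)benzene | COCOc1c(OCOC)c(Br)ccc1OC
F4 | step 5 | 4-bromo-3-methoxy-2-(methoxymethoxy)-6-(2-methylbut-3-en-2-yl)phenol | C=CC(C)(C)c1cc(Br)c(OC)c(OCOC)c1O
F5 | step 5 | 1-bromo-2-methoxy-3,4-bis(methoxymethoxy)-5-(2-methylbut-3-en-2-yl)benzene | C=CC(C)(C)c1cc(Br)c(OC)c(OCOC)c1OCOC
F6 | step 8 | 3,4-dihydroxy-2-methoxy-5-(2-methylbut-3-en-2-yl)benzaldehyde | C=CC(C)(C)c1cc(C=O)c(OC)c(O)c1O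
F7 | step 8 | [2-(4-hydroxyphenyl)-2-oxoethyl]triphenylphosphonium bromide | O=C(C[P+](c1ccccc1)(c1ccccc1)c1ccccc1)c1ccc(O)cc1.[Br-]
F8 | step 8 | 1-(4-hydroxyphenyl)-2-(triphenyl-λ5-phosphanylidene)ethan-1-one | O=C(C=P(c1ccccc1)(c1ccccc1)c1ccccc1)c1ccc(O)cc1
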